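## Structural features

The target is an isoflavone: ring A is fused to the pyran-4-one ring C, C3 carries the aryl ring B, and C7 carries a free hydroxyl group. Ring B is fused through O4' and C5' to a 2,2-dimethyl-2H-pyran (ring D) and bears a methoxy group at C3', so rings B and D together form an 8-methoxy-2,2-dimethyl-2H-chromen-6-yl unit. There is no stereocentre; the questions are regiochemical: the oxygen pattern of ring A, the site of fusion of ring D, and the distinction between the two phenolic oxygens O7 and O4'. The fragile groups are the styrene-like C3''=C4'' double bond of ring D (it adds acid and is hydrogenated easily), C2 of the chromone (hydroxide opens ring C there) and the acidic 7-hydroxyl group. The real difficulty is the order of events: closing ring C by electrophilic chemistry needs acid, ring D does not tolerate it, and the last deprotection must spare ring D. The key step uses the fact that C4a is ortho to O1 and para to O7. In an open-chain aryl vinyl ether this is the most nucleophilic free carbon of a resorcinol diether, so C4–C4a can be the last bond of ring C. Ring B has a single free carbon ortho to O4' (C5'), which fixes the position of ring D.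

## Logic of the disconnections

14 to 13: the bond between O7 and an allyl group is put back. O7 must be an ether while ring C closes and must be freed last without hydrogen or acid, because of ring D. Zerovalent palladium removes an allyl group under neutral conditions. The forward step must ionise the allyl aryl ether faster than the hindered cyclic tertiary allylic ether of ring D.

13 to 11: the C5'–C4'' bond is cut while O4' keeps its tertiary carbon, so ring D becomes a 2-methylbut-3-yn-2-yl ether on O4'. Ring D cannot pass through acid, but its five carbons can in this form, and the same group protects O4'. Two identical benzyl ethers on O7 and O4' would be the conventional choice. They would free both phenols at once, need hydrogen next to the chromone double bond, and force a selective reprotection of O7 before ring D is built. The differentiated pair removes those operations. The forward cascade must go to C5' at a temperature below that at which the allyl ether on O7 rearranges.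

11 to 9: the C4–C4a bond is cut (key step). Ring C opens to an aryl vinyl ether acid, and ring A becomes a simple monoprotected resorcinol. The forward acylation must go para to the allyloxy group and not between the two oxygens, needs the isomer with aryloxy cis to the acid (Z) or its formation in the flask, and must leave the tertiary propargylic ether intact.

9 to 8: the acid is traced back to its methyl ester, because the ester is needed for the enolate chemistry earlier and the free acid for activation. The forward hydrolysis must attack the acyl carbon and not the β-carbon.

8 to 6 and 7: the O1–C2 vinyl ether bond is cut. This divides the molecule into its two aromatic halves, and 7 brings the complete oxygen pattern of ring A. The forward step needs the phenoxide to attack the β-carbon of 6 and not the sulfur atom.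

6 to 5: the O–S bond is cut; the enol oxygen is turned into a leaving group only when needed. The forward step should give the Z sulfonate if possible, although the route does not depend on it.

5 to 3 and 4: the bond between the α-carbon and the future C2 is cut, a crossed Claisen condensation in which only 3 can enolise and 4 supplies one carbon. The forward step needs the ester α-hydrogen, not the alkyne hydrogen, to be removed.

3 to 1 and 2: the bond between O4' and the tertiary carbon is cut, giving two catalogue compounds. A tertiary propargylic chloride does not alkylate a phenoxide by direct displacement, so the forward step needs copper catalysis.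

## Other disconnections considered

Alternative 1: Ring C is cut at C3–C4 and O1–C2. In the forward direction 7-(tert-butyldimethylsilyloxy)-2,2-dimethyl-4H-1,3-benzodioxin-4-one A1 would be irradiated near 300 nm, lose acetone and give a quinoketene. This would add 4-(2-methoxyvinyl)-2-methoxy-1-(2-methylbut-3-yn-2-yloxy)benzene A2 in a [4+2] sense, and loss of methanol would give 7-(tert-butyldimethylsilyloxy)-3-[3-methoxy-4-(2-methylbut-3-yn-2-yloxy)phenyl]chromen-4-one A3.
- In favour: two bonds of ring C form in one operation, the polarity matches (ketene carbon to the aryl-bearing enol ether carbon, ring oxygen to the methoxy-bearing carbon), and the medium is neutral.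
- Better than the chosen plan: the tertiary propargylic ether is at no risk from acid, and the oxygen pattern of ring A is fixed by the salicylate and does not depend on relative nucleophilicity. The plan is also more convergent, with a shorter longest linear sequence (about five against eight).
- Equal: it uses the same latent form of ring D and needs the same thermal ring closure afterwards.
- Against it: it needs photochemical equipment and dilution. The quinoketene is a high-energy species that water or a second ketene molecule can intercept, and the enol ether can isomerise or absorb light itself. Capture of such ketenes by simple enol ethers is thinly precedented compared with the ionic acylation chosen here. The aryl silyl ether is also more labile than an allyl ether.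

Alternative 2: Ring D is cut at C4''–C3'' and O1''–C2''. In the forward direction 3-(3-formyl-4-hydroxy-5-methoxyphenyl)-7-pivaloyloxychromen-4-one A4, trimethyl orthoformate and Sc(OTf)3 would give a methoxy-substituted ortho-quinone methide (an oxocarbenium ion). Isobutene would add to it to give 3-(4,8-dimethoxy-2,2-dimethylchroman-6-yl)-7-pivaloyloxychromen-4-one A5, racemic at C4''. Loss of methanol and removal of the pivalate would follow.
- In favour: the formyl carbon fixes the site of ring D, the polarity is well matched (the terminal carbon of isobutene to the benzylic carbon, the tertiary end to oxygen), isobutene is cheap, and no heating to 140 °C is needed.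
- Equal: regiochemical certainty for ring D, since ring B has only one free ortho carbon in the chosen plan too.
- Better: ring B carries no acid-labile ether while ring C is built.
- Against it: the cut concerns ring D only, so the chromone still has to be made by some other ring closure. The formyl group must also be introduced on ring B. The stereocentre that forms is thrown away in an extra acid elimination that the product chromene must survive. A gas and a Lewis acid are handled next to a chromone carbonyl and an aryl ester. The step count would exceed that of the chosen plan by at least three.

Alternative 3: Ring C is cut at O1–C8a. In the forward direction 1-[4-(allyloxy)-2-fluorophenyl]-3-hydroxy-2-(8-methoxy-2,2-dimethyl-2H-chromen-6-yl)prop-2-en-1-one A6 would be treated with K2CO3 in DMF. The enolate oxygen would displace the fluoride ortho to the ketone to give 7-allyloxy-3-(8-methoxy-2,2-dimethyl-2H-chromen-6-yl)chromen-4-one A7, which has the same structure as 13.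
- In favour: only base is used, so ring D can be in place before ring C closes.
- Better than the chosen plan: the position of the fluorine defines the regiochemistry of ring A, so there is no ortho/para question.
- Equal: the end game is the same deallylation.
- Against it: the allyloxy group para to the ketone weakens the activation of the fluoride, so heating would be needed. A6 requires a 2-fluoro deoxybenzoin assembled from two fragments that are not simple catalogue compounds. Joining them by enolate arylation with zerovalent palladium would conflict with the allyl ether, and joining them by acylation would expose the chromene to acid. Overall it would be longer than the chosen plan.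

Key step: step 6

Assumption: 6, 8 and 9 are drawn as single Z isomers, but each may form as an E/Z mixture. This is harmless because both isomers of 9 should converge on 11 in step 6. 3-(Allyloxy)phenol 7 is taken as a catalogue compound.

## Route

Step 1
Reactants: 1 methyl homovanillate [methyl 2-(4-hydroxy-3-methoxyphenyl)acetate]; 2 3-chloro-3-methylbut-1-yne
Product: 3 methyl 2-[3-methoxy-4-(2-methylbut-3-yn-2-yloxy)phenyl]acetate
Conditions: CuCl2·2H2O (cat.), DBU, MeCN, 0 °C
Reagents that add atoms: 3-chloro-3-methylbut-1-yne (2), CC(C)(Cl)C#C
Why: Copper-catalysed propargylic etherification: the copper acetylide of 2 ionises to an allenylidene-type electrophile that the phenoxide of 1 captures at the tertiary carbon, and the amidine base at 0 °C leaves the methyl ester alone. The ether protects O4' and installs all five carbons of ring D.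

Step 2
Reactants: 3 methyl 2-[3-methoxy-4-(2-methylbut-3-yn-2-yloxy)phenyl]acetate; 4 methyl formate
Product: 5 methyl (Z)-3-hydroxy-2-[3-methoxy-4-(2-methylbut-3-yn-2-yloxy)phenyl]acrylate (hydrogen-bonded enol form of the α-formyl ester)
Conditions: NaH, HCO2Me, THF, 0 °C to rt; then cold 1 M HCl
Reagents that add atoms: methyl formate (4), COC=O
Why: Crossed Claisen condensation (C-formylation) of the arylacetate enolate with a formate that cannot enolise; formation of the stabilised enolate of 5 drives it. The alkyne hydrogen is far less acidic than the benzylic ester hydrogen and NaH in THF should not metalate it.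

Step 3
Reactants: 5 methyl (Z)-3-hydroxy-2-[3-methoxy-4-(2-methylbut-3-yn-2-yloxy)phenyl]acrylate
Product: 6 methyl (Z)-2-[3-methoxy-4-(2-methylbut-3-yn-2-yloxy)phenyl]-3-(tosyloxy)acrylate
Conditions: TsCl, TMEDA, LiCl, MeCN, 0 °C
Reagents that add atoms: p-toluenesulfonyl chloride, Cc1ccc(cc1)S(Cl)(=O)=O
Why: O-Sulfonylation of the enol, a vinylogous acid. Lithium chelation between the enolate oxygen and the ester carbonyl should favour the Z sulfonate, and the enol oxygen becomes a leaving group on an electrophilic β-carbon.

Step 4
Reactants: 6 methyl (Z)-2-[3-methoxy-4-(2-methylbut-3-yn-2-yloxy)phenyl]-3-(tosyloxy)acrylate; 7 3-(allyloxy)phenol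
Product: 8 methyl (Z)-3-[3-(allyloxy)phenoxy]-2-[3-methoxy-4-(2-methylbut-3-yn-2-yloxy)phenyl]acrylate
Conditions: Cs2CO3, DMF, rt to 40 °C
Reagents that add atoms: 3-(allyloxy)phenol (7), Oc1cccc(OCC=C)c1
Why: Nucleophilic vinylic substitution by addition–elimination: the phenoxide adds to the unhindered β-carbon, and the carbanion stabilised by ester and aryl expels tosylate, normally with retention of geometry. This forms the O1–C2 bond and joins the two aromatic halves.

Step 5
Reactants: 8 methyl (Z)-3-[3-(allyloxy)phenoxy]-2-[3-methoxy-4-(2-methylbut-3-yn-2-yloxy)phenyl]acrylate
Product: 9 (Z)-3-[3-(allyloxy)phenoxy]-2-[3-methoxy-4-(2-methylbut-3-yn-2-yloxy)phenyl]acrylic acid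
Conditions: LiOH·H2O, THF/MeOH/H2O, rt; then cold 1 M HCl to pH 3
Reagents that add atoms: lithium hydroxide, [Li+].[OH-]
Why: Ester saponification by acyl substitution; at room temperature it should outrun conjugate attack at the β-carbon, as in the usual hydrolysis of 3-aryloxyacrylates. Both ethers are inert to base, and the brief cold acidification should spare the tertiary ether.

Step 6
Reactants: 9 (Z)-3-[3-(allyloxy)phenoxy]-2-[3-methoxy-4-(2-methylbut-3-yn-2-yloxy)phenyl]acrylic acid
Product: 11 7-(allyloxy)-3-[3-methoxy-4-(2-methylbut-3-yn-2-yloxy)phenyl]-4H-chromen-4-one, via mixed trifluoroacetic anhydride 10 (not isolated)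
Conditions: (CF3CO)2O, CH2Cl2 (dilute), 0 °C to rt; then aq. NaHCO3
Reagents that add atoms: none
Why: Trifluoroacetic anhydride converts the acid into the mixed anhydride 10, which, directly or through the acylium ion it can form once one equivalent of CF3CO2H is present, acylates ring A at the carbon ortho to the vinyl ether oxygen and para to the allyloxy group; loss of a proton restores the aromatic ring, an intramolecular Friedel–Crafts acylation. The closest known reaction type is the acid-mediated ring closure of 3-aryloxyacrylic acids to chromones, run here with anhydride activation for mildness. Ring C closes in a 6-exo-trig mode at the anhydride carbonyl (6-exo-dig if the free acylium ion is the electrophile), with the C2=C3 double bond inside the new ring. No stereocentre is formed. Only the Z acid, with aryloxy and acyl groups cis, can reach the ring; any E isomer should equilibrate because the acylium ion stabilised by the β-oxygen has oxocarbenium–ketene character with easy rotation about C2–C3, and because protonation at the α-carbon is reversible, so ring closure drains both isomers. The position para to the alkyl aryl ether oxygen is the more activated (O1, a vinylogous carbonate oxygen, is the weaker donor) and the less hindered, so attack between the two oxygens should be minor. The tertiary propargylic ether should survive one equivalent of CF3CO2H in cold dilute CH2Cl2 because the ethynyl group destabilises the tertiary cation, and the allyl ether is inert under these conditions.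

Step 7
Reactants: 11 7-(allyloxy)-3-[3-methoxy-4-(2-methylbut-3-yn-2-yloxy)phenyl]-4H-chromen-4-one
Product: 13 7-(allyloxy)-3-(8-methoxy-2,2-dimethyl-2H-chromen-6-yl)-4H-chromen-4-one, via ortho-allenylphenol 12 (not isolated)
Conditions: o-xylene, 140 °C
Reagents that add atoms: none
Why: Thermal aryl propargyl ether cascade: Claisen rearrangement to C5', the only free ortho carbon (the other bears the methoxy group), enolisation to 12, a 1,5-hydrogen shift and a 6π oxa-electrocyclisation close ring D. A simple allyl aryl ether on the electron-poor ring A needs a much higher temperature to rearrange.

Step 8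
Reactants: 13 7-(allyloxy)-3-(8-methoxy-2,2-dimethyl-2H-chromen-6-yl)-4H-chromen-4-one
Product: 14 7-hydroxy-3-(8-methoxy-2,2-dimethyl-2H-chromen-6-yl)-4H-chromen-4-one (target)
Conditions: Pd(PPh3)4 (cat.), morpholine, THF, rt
Reagents that add atoms: none
Why: Tsuji–Trost deallylation: zerovalent palladium ionises the allyl aryl ether, whose leaving group is the phenoxide of a vinylogous acid, and morpholine captures the π-allyl complex. The cyclic ether of ring D is tertiary, hindered and part of a trisubstituted styrene, so it should not ionise, and no hydrogen or acid is involved.

## Compound list

1 | methyl homovanillate, methyl 2-(4-hydroxy-3-methoxyphenyl)acetate | COC(=O)Cc1ccc(O)c(OC)c1 | starting material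
2 | 3-chloro-3-methylbut-1-yne | CC(C)(Cl)C#C | starting material
3 | methyl 2-[3-methoxy-4-(2-methylbut-3-yn-2-yloxy)phenyl]acetate | COC(=O)Cc1ccc(OC(C)(C)C#C)c(OC)c1 | intermediate
4 | methyl formate | COC=O | starting material
5 | methyl (Z)-3-hydroxy-2-[3-methoxy-4-(2-methylbut-3-yn-2-yloxy)phenyl]acrylate | COC(=O)/C(=C\O)c1ccc(OC(C)(C)C#C)c(OC)c1 | intermediate
6 | methyl (Z)-2-[3-methoxy-4-(2-methylbut-3-yn-2-yloxy)phenyl]-3-(tosyloxy)acrylate | COC(=O)/C(=C\OS(=O)(=O)c1ccc(C)cc1)c1ccc(OC(C)(C)C#C)c(OC)c1 | intermediate
7 | 3-(allyloxy)phenol | Oc1cccc(OCC=C)c1 | starting material
8 | methyl (Z)-3-[3-(allyloxy)phenoxy]-2-[3-methoxy-4-(2-methylbut-3-yn-2-yloxy)phenyl]acrylate | COC(=O)/C(=C\Oc1cccc(OCC=C)c1)c1ccc(OC(C)(C)C#C)c(OC)c1 | intermediate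
9 | (Z)-3-[3-(allyloxy)phenoxy]-2-[3-methoxy-4-(2-methylbut-3-yn-2-yloxy)phenyl]acrylic acid | OC(=O)/C(=C\Oc1cccc(OCC=C)c1)c1ccc(OC(C)(C)C#C)c(OC)c1 | intermediate
10 | (Z)-3-[3-(allyloxy)phenoxy]-2-[3-methoxy-4-(2-methylbut-3-yn-2-yloxy)phenyl]acrylic trifluoroacetic anhydride | O=C(OC(=O)C(F)(F)F)/C(=C\Oc1cccc(OCC=C)c1)c1ccc(OC(C)(C)C#C)c(OC)c1 | intermediate
11 | 7-(allyloxy)-3-[3-methoxy-4-(2-methylbut-3-yn-2-yloxy)phenyl]-4H-chromen-4-one | COc1cc(-c2coc3cc(OCC=C)ccc3c2=O)ccc1OC(C)(C)C#C | intermediate
12 | 7-(allyloxy)-3-[4-hydroxy-3-methoxy-5-(3-methylbuta-1,2-dien-1-yl)phenyl]-4H-chromen-4-one | COc1cc(-c2coc3cc(OCC=C)ccc3c2=O)cc(C=C=C(C)C)c1O | intermediate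
13 | 7-(allyloxy)-3-(8-methoxy-2,2-dimethyl-2H-chromen-6-yl)-4H-chromen-4-one | COc1cc(-c2coc3cc(OCC=C)ccc3c2=O)cc2c1OC(C)(C)C=C2 | intermediate
14 | 7-hydroxy-3-(8-methoxy-2,2-dimethyl-2H-chromen-6-yl)-4H-chromen-4-one | COc1cc(-c2coc3cc(O)ccc3c2=O)cc2c1OC(C)(C)C=C2 | target

## Step count and risks

Total step count: 8. Longest linear sequence: 8 steps (1 to 14).

Step 6 (key step). The most likely failures are acid-induced ionisation of the tertiary propargylic ether on ring B, closure at the carbon between the two oxygens, and slow E-to-Z equilibration that leaves activated acid unreacted. The first is the most serious, because the freed phenol would then be trifluoroacetylated and the latent ring D lost. The fallback sets out from 9 and accepts the loss on purpose. After ring closure with trifluoroacetic anhydride, CF3CO2H is added until ether cleavage is complete. Work-up with NaHCO3 in aqueous methanol removes any trifluoroacetate from the phenol and gives 7-(allyloxy)-3-(4-hydroxy-3-methoxyphenyl)-4H-chromen-4-one F1. Ring D is then built by a different reaction: F1, 3-methylbut-2-enal, PhB(OH)2 and acetic acid in refluxing toluene with azeotropic removal of water. This is an ortho-selective condensation through a cyclic aryl boronate, followed by quinone methide formation and 6π ring closure. It comes back to the route at 13 and replaces steps 6 and 7 without adding a step.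

Step 4. The phenoxide may attack the sulfur atom of the enol tosylate instead of the β-carbon. That sulfonyl transfer would return the enolate of 5 and consume 7. The fallback sets out from 5, which is converted with PPh3 and CCl4 in MeCN (Appel-type deoxychlorination of the enol) into methyl (Z)-3-chloro-2-[3-methoxy-4-(2-methylbut-3-yn-2-yloxy)phenyl]acrylate F2. This vinyl chloride has no second electrophilic centre. Its chloride is displaced by the phenoxide of 7 (Cs2CO3, DMF), which comes back to the route at 8.

Step 5. Hydroxide may add to the β-carbon and expel the aryloxide, the reverse of step 4, which would split the molecule into its halves. The fallback sets out from 8 and cleaves the ester at the methyl carbon instead: LiI in refluxing ethyl acetate (nucleophilic demethylation, alkyl–oxygen cleavage) and then cold dilute HCl give 9 without any hydroxide. The detour makes no new compound (F0) and comes back to the route at 9.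

Step 7. Prolonged heating may start a Claisen rearrangement of the allyl ether on O7, or the allenyl and quinone methide intermediates may oligomerise at high concentration. The fallback sets out from 11 and closes ring D at room temperature by hydroarylation: Ph3PAuNTf2 (cat.) in CH2Cl2. The monovalent gold activates the alkyne and C5' attacks its terminal carbon in a 6-endo-dig mode, a known reaction of aryl propargyl ethers. The detour makes no new compound (F0) and comes back to the route at 13.

## Further compounds

F1 | step 6 | 7-(allyloxy)-3-(4-hydroxy-3-methoxyphenyl)-4H-chromen-4-one | COc1cc(-c2coc3cc(OCC=C)ccc3c2=O)ccc1O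
F2 | step 4 | methyl (Z)-3-chloro-2-[3-methoxy-4-(2-methylbut-3-yn-2-yloxy)phenyl]acrylate | COC(=O)/C(=C\Cl)c1ccc(OC(C)(C)C#C)c(OC)c1
F0 | step 5 | none | none
F0 | step 7 | none | none
A1 | alternative 1 | 7-(tert-butyldimethylsilyloxy)-2,2-dimethyl-4H-1,3-benzodioxin-4-one | CC1(C)OC(=O)c2ccc(O[Si](C)(C)C(C)(C)C)cc2O1
A2 | alternative 1 | 4-(2-methoxyvinyl)-2-methoxy-1-(2-methylbut-3-yn-2-yloxy)benzene | COC=Cc1ccc(OC(C)(C)C#C)c(OC)c1
A3 | alternative 1 | 7-(tert-butyldimethylsilyloxy)-3-[3-methoxy-4-(2-methylbut-3-yn-2-yloxy)phenyl]chromen-4-one | COc1cc(-c2coc3cc(O[Si](C)(C)C(C)(C)C)ccc3c2=O)ccc1OC(C)(C)C#C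
A4 | alternative 2 | 3-(3-formyl-4-hydroxy-5-methoxyphenyl)-7-pivaloyloxychromen-4-one | COc1cc(-c2coc3cc(OC(=O)C(C)(C)C)ccc3c2=O)cc(C=O)c1O
A5 | alternative 2 | 3-(4,8-dimethoxy-2,2-dimethylchroman-6-yl)-7-pivaloyloxychromen-4-one (racemic at chroman C4) | COc1cc(-c2coc3cc(OC(=O)C(C)(C)C)ccc3c2=O)cc2c1OC(C)(C)CC2OC
A6 | alternative 3 | 1-[4-(allyloxy)-2-fluorophenyl]-3-hydroxy-2-(8-methoxy-2,2-dimethyl-2H-chromen-6-yl)prop-2-en-1-one | C=CCOc1ccc(C(=O)C(=CO)c2cc(OC)c3OC(C)(C)C=Cc3c2)c(F)c1
A7 | alternative 3 | 7-allyloxy-3-(8-methoxy-2,2-dimethyl-2H-chromen-6-yl)chromen-4-one | C=CCOc1ccc2c(c1)occ(-c1cc(OC)c3OC(C)(C)C=Cc3c1)c2=O
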